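**Retrosynthetic overview**
- The carbocycle (ring A) is closed last by ring-closing metathesis at C4=C5; the 6,7-cis pair comes from a reagent-controlled syn-aldol of ketone 19 with acrolein.
- Ketone 19 comes from a Negishi coupling at C7a of a lactone-derived dienyl ketene-acetal phosphate with the zinc enolate of 4-phenylbutan-2-one; C4/C5 come from α-acetylation and O-methylation of the lactone.
- Key step: the cis-lactone 9 is made by carbene-catalysed homoenolate annulation, in which the β-carbon of an enal (normally electrophilic) attacks an aldehyde carbon to form C2–C3, O1–C7a and both stereocentres at once.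
- Ring order: oxolanone (lactone) first, then its conversion to the 2,3-dihydrofuran enol ether, then ring A.

Assumption: the absolute sense of induction of the two chiral reagents (triazolium carbene, step 5; diisopinocampheylboron enolate, step 9) is taken as drawn; both are available in either mirror-image form and the antipode is used if a test run shows the opposite sense.

**Step 1**
Reactants: 1 methyl 3-formyl-4-hydroxybenzoate
Product: 2 methyl 3-formyl-4-[tri(propan-2-yl)silyloxy]benzoate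
Conditions: iPr3SiCl, imidazole, DMF, 25 °C
Reagents that add atoms: chlorotri(propan-2-yl)silane, CC(C)[Si](Cl)(C(C)C)C(C)C
Why: Silyl ether protection of the phenol, which would otherwise trap the acyl azolium of step 5 as a dihydrocoumarin; no stereocentre is formed.

**Step 2**
Reactants: 2 methyl 3-formyl-4-[tri(propan-2-yl)silyloxy]benzoate; 3 2-(triphenylphosphoranylidene)acetaldehyde
Product: 4 methyl 3-[(E)-3-oxoprop-1-enyl]-4-[tri(propan-2-yl)silyloxy]benzoate
Conditions: toluene, 80 °C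
Reagents that add atoms: none
Why: Wittig olefination with a stabilised ylide gives the E-enal; no stereocentre is formed.

**Step 3**
Reactants: 5 2-methylbut-3-en-2-ol
Product: 6 triethyl[(2-methylbut-3-en-2-yl)oxy]silane
Conditions: Et3SiOTf, 2,6-lutidine, CH2Cl2, 0 °C
Reagents that add atoms: triethylsilyl trifluoromethanesulfonate, CC[Si](CC)(CC)OS(=O)(=O)C(F)(F)F
Why: Silyl triflate protection of the hindered tertiary alcohol, which must not be acylated or phosphorylated in steps 6 and 7.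

**Step 4**
Reactants: 6 triethyl[(2-methylbut-3-en-2-yl)oxy]silane
Product: 8 2-methyl-2-(triethylsilyloxy)propanal, via ozonide 7 (not isolated)
Conditions: O3, CH2Cl2, −78 °C; then PPh3, −78 to 25 °C
Reagents that add atoms: ozone, [O-][O+]=O
Why: Ozonolysis with reductive work-up cleaves the vinyl group to a non-enolisable α-silyloxy aldehyde.

**Step 5**
Reactants: 4 methyl 3-[(E)-3-oxoprop-1-enyl]-4-[tri(propan-2-yl)silyloxy]benzoate; 8 2-methyl-2-(triethylsilyloxy)propanal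
Product: 9 methyl 3-[(2R,3R)-5-oxo-2-[2-(triethylsilyloxy)propan-2-yl]oxolan-3-yl]-4-[tri(propan-2-yl)silyloxy]benzoate (2,3-cis lactone)
Conditions: (5aR,10bS)-2-mesityl-indeno[2,1-b]triazolo[4,3-d][1,4]oxazinium chloride (10 mol%), DBU (15 mol%), THF, 25 °C; 8 in threefold excess, slow addition of 4
Reagents that add atoms: none
Why: Proposed new method: the carbene turns the enal into a Breslow-type homoenolate whose β-carbon adds to the activated, non-enolisable aldehyde 8, and the resulting alkoxide closes onto the acyl azolium to give the cis-4,5-disubstituted lactone; the chiral triazolium shields one enal face and so sets C2 and C3 together (minor trans isomer removed by chromatography). The closest known reaction type is the carbene-catalysed enal–aldehyde homoenolate annulation to cis-γ-butyrolactones, whose enantioselective forms are established mainly for activated ketones.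

**Step 6**
Reactants: 9 cis-lactone (as above); 10 1-acetylimidazole
Product: 13 methyl 3-[(2R,3S)-4-(1-methoxyethylidene)-5-oxo-2-[2-(triethylsilyloxy)propan-2-yl]oxolan-3-yl]-4-[tri(propan-2-yl)silyloxy]benzoate (E/Z mixture), via lactone lithium enolate 11 (not isolated), via acetyl-lactone lithium enolate 12 (not isolated)
Conditions: LiN(SiMe3)2 (2.2 equiv), THF, −78 °C; 10; then DMPU, MeOTf (3 equiv), −78 to 0 °C
Reagents that add atoms: methyl trifluoromethanesulfonate, COS(=O)(=O)C(F)(F)F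
Why: Claisen C-acylation of the lactone enolate, then O-alkylation of the β-keto-lactone enolate by a hard methylating agent in a dipolar cosolvent (hindered tertiary α-carbon disfavours C-methylation); C2 and C3 are untouched (the descriptor at C3 changes by priority only).

**Step 7**
Reactants: 13 methoxyethylidene lactone (as above)
Product: 15 methyl 3-[(2R,3S)-5-(diphenoxyphosphoryloxy)-4-(1-methoxyethenyl)-2-[2-(triethylsilyloxy)propan-2-yl]-2,3-dihydrofuran-3-yl]-4-[tri(propan-2-yl)silyloxy]benzoate, via potassium dienolate 14 (not isolated)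
Conditions: KN(SiMe3)2, THF/DMPU, −78 °C; then (PhO)2P(O)Cl
Reagents that add atoms: diphenyl phosphorochloridate, O=P(Cl)(Oc1ccccc1)Oc1ccccc1
Why: γ-Deprotonation of the vinylogous carbonate (as in Brassard-diene formation) and O-phosphorylation of the only enolate oxygen gives a ketene-acetal phosphate that already carries the ring-A diene pattern with a leaving group at C7a.

**Step 8**
Reactants: 15 dienyl phosphate (as above); 16 4-phenylbutan-2-one
Product: 19 methyl 3-[(2R,3S)-4-(1-methoxyethenyl)-5-(2-oxo-4-phenylbutyl)-2-[2-(triethylsilyloxy)propan-2-yl]-2,3-dihydrofuran-3-yl]-4-[tri(propan-2-yl)silyloxy]benzoate, via lithium enolate 17 (not isolated), via chlorozinc enolate 18 (not isolated)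
Conditions: 16, LiN(iPr)2, THF, −78 °C; ZnCl2; then 15, Pd(PPh3)4 (5 mol%), THF, 50 °C
Reagents that add atoms: none
Why: Negishi cross-coupling of a lactone-derived ketene-acetal phosphate with the kinetic (methyl-side) zinc enolate forms C7–C7a while O1 stays on C7a; the aryl ester survives because no hard nucleophile is used.

**Step 9**
Reactants: 19 ketone (as above); 20 prop-2-enal
Product: 23 methyl 3-[(2R,3S)-5-[(4S,5S)-5-hydroxy-3-oxo-1-phenylhept-6-en-4-yl]-4-(1-methoxyethenyl)-2-[2-(triethylsilyloxy)propan-2-yl]-2,3-dihydrofuran-3-yl]-4-[tri(propan-2-yl)silyloxy]benzoate, via Z-boron enolate 21 (not isolated), via boron aldolate 22 (not isolated)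
Conditions: (+)-Ipc2BOTf, iPr2NEt, CH2Cl2, −78 to −20 °C; 20, −78 °C; then MeOH, pH 7 buffer, H2O2, 0 °C
Reagents that add atoms: none
Why: Paterson-type boron aldol: the more acidic C–H (between the ketone and the dienol-ether carbon) is removed to give the Z-enol borinate, whose chair Zimmerman–Traxler transition state gives the syn adduct (the future 6,7-cis pair), while the isopinocampheyl ligands choose the aldehyde face, so both new centres are reagent-controlled and independent of the remote dihydrofuran centres.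

**Step 10**
Reactants: 23 syn-aldol (as above)
Product: 24 methyl 3-[(2R,3S,6S,7S)-6-hydroxy-4-methoxy-7-(3-phenylpropanoyl)-2-[2-(triethylsilyloxy)propan-2-yl]-2,3,6,7-tetrahydro-1-benzofuran-3-yl]-4-[tri(propan-2-yl)silyloxy]benzoate
Conditions: second-generation Grubbs catalyst RuCl2(H2IMes)(PCy3)(=CHPh) (10 mol%), toluene (2 mM), 40 °C
Reagents that add atoms: none
Why: Ring-closing metathesis between the vinyl group and the 1,1-disubstituted methyl enol ether closes ring A under neutral conditions, so the C7 hydrogen, the aldol and the unconjugated diene are formed without base or acid; no new stereocentre.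

**Step 11**
Reactants: 24 bis-silyl ether (as above)
Product: 25 methyl 4-hydroxy-3-[(2R,3S,6S,7S)-6-hydroxy-2-(2-hydroxypropan-2-yl)-4-methoxy-7-(3-phenylpropanoyl)-2,3,6,7-tetrahydro-1-benzofuran-3-yl]benzoate (CNP0080427.1)
Conditions: Bu4NF, AcOH (1:1, 3 equiv), THF, 0 to 25 °C
Reagents that add atoms: none
Why: Acetic-acid-buffered fluoride removes both silyl ethers without free base, avoiding retro-aldol, dehydration to the arene and double-bond migration; stereocentres are untouched.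

**Compound list**
1 | methyl 3-formyl-4-hydroxybenzoate | COC(=O)c1ccc(O)c(C=O)c1 | starting material
2 | methyl 3-formyl-4-[tri(propan-2-yl)silyloxy]benzoate | COC(=O)c1ccc(O[Si](C(C)C)(C(C)C)C(C)C)c(C=O)c1 | intermediate
3 | 2-(triphenylphosphoranylidene)acetaldehyde | O=CC=P(c1ccccc1)(c1ccccc1)c1ccccc1 | starting material
4 | methyl 3-[(E)-3-oxoprop-1-enyl]-4-[tri(propan-2-yl)silyloxy]benzoate | COC(=O)c1ccc(O[Si](C(C)C)(C(C)C)C(C)C)c(/C=C/C=O)c1 | intermediate
5 | 2-methylbut-3-en-2-ol | C=CC(C)(C)O | starting material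
6 | triethyl[(2-methylbut-3-en-2-yl)oxy]silane | C=CC(C)(C)O[Si](CC)(CC)CC | intermediate
7 | 3-[2-(triethylsilyloxy)propan-2-yl]-1,2,4-trioxolane (ozonide, not isolated) | CC[Si](CC)(CC)OC(C)(C)C1OCOO1 | intermediate
8 | 2-methyl-2-(triethylsilyloxy)propanal | O=CC(C)(C)O[Si](CC)(CC)CC | intermediate
9 | methyl 3-[(2R,3R)-5-oxo-2-[2-(triethylsilyloxy)propan-2-yl]oxolan-3-yl]-4-[tri(propan-2-yl)silyloxy]benzoate | COC(=O)c1ccc(O[Si](C(C)C)(C(C)C)C(C)C)c([C@H]2CC(=O)O[C@H]2C(C)(C)O[Si](CC)(CC)CC)c1 | intermediate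
10 | 1-acetylimidazole | CC(=O)n1ccnc1 | starting material
11 | lithium enolate of lactone 9 (not isolated) | COC(=O)c1ccc(O[Si](C(C)C)(C(C)C)C(C)C)c([C@H]2C=C([O-])O[C@H]2C(C)(C)O[Si](CC)(CC)CC)c1.[Li+] | intermediate
12 | lithium enolate of the 4-acetyl derivative of lactone 9 (not isolated) | COC(=O)c1ccc(O[Si](C(C)C)(C(C)C)C(C)C)c([C@H]2C(=C(C)[O-])C(=O)O[C@H]2C(C)(C)O[Si](CC)(CC)CC)c1.[Li+] | intermediate
13 | methyl 3-[(2R,3S)-4-(1-methoxyethylidene)-5-oxo-2-[2-(triethylsilyloxy)propan-2-yl]oxolan-3-yl]-4-[tri(propan-2-yl)silyloxy]benzoate | COC(=O)c1ccc(O[Si](C(C)C)(C(C)C)C(C)C)c([C@H]2C(=C(C)OC)C(=O)O[C@H]2C(C)(C)O[Si](CC)(CC)CC)c1 | intermediate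
14 | potassium dienolate of 13 (not isolated) | COC(=O)c1ccc(O[Si](C(C)C)(C(C)C)C(C)C)c([C@H]2C(C(=C)OC)=C([O-])O[C@H]2C(C)(C)O[Si](CC)(CC)CC)c1.[K+] | intermediate
15 | methyl 3-[(2R,3S)-5-(diphenoxyphosphoryloxy)-4-(1-methoxyethenyl)-2-[2-(triethylsilyloxy)propan-2-yl]-2,3-dihydrofuran-3-yl]-4-[tri(propan-2-yl)silyloxy]benzoate | COC(=O)c1ccc(O[Si](C(C)C)(C(C)C)C(C)C)c([C@H]2C(C(=C)OC)=C(OP(=O)(Oc3ccccc3)Oc3ccccc3)O[C@H]2C(C)(C)O[Si](CC)(CC)CC)c1 | intermediate
16 | 4-phenylbutan-2-one | CC(=O)CCc1ccccc1 | starting material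
17 | lithium 4-phenylbut-1-en-2-olate (not isolated) | [Li+].[O-]C(=C)CCc1ccccc1 | intermediate
18 | chlorozinc 4-phenylbut-1-en-2-olate (not isolated) | C=C(CCc1ccccc1)O[Zn]Cl | intermediate
19 | methyl 3-[(2R,3S)-4-(1-methoxyethenyl)-5-(2-oxo-4-phenylbutyl)-2-[2-(triethylsilyloxy)propan-2-yl]-2,3-dihydrofuran-3-yl]-4-[tri(propan-2-yl)silyloxy]benzoate | COC(=O)c1ccc(O[Si](C(C)C)(C(C)C)C(C)C)c([C@H]2C(C(=C)OC)=C(CC(=O)CCc3ccccc3)O[C@H]2C(C)(C)O[Si](CC)(CC)CC)c1 | intermediate
20 | prop-2-enal | C=CC=O | starting material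
21 | (Z)-diisopinocampheylboron enolate of 19 (not isolated) | COC(=O)c1ccc(O[Si](C(C)C)(C(C)C)C(C)C)c([C@H]2C(C(=C)OC)=C(/C=C(/CCc3ccccc3)OB([C@H]3C[C@H]4C[C@@H]([C@@H]3C)C4(C)C)[C@H]3C[C@H]4C[C@@H]([C@@H]3C)C4(C)C)O[C@H]2C(C)(C)O[Si](CC)(CC)CC)c1 | intermediate
22 | diisopinocampheylborinate of aldol 23 (not isolated) | COC(=O)c1ccc(O[Si](C(C)C)(C(C)C)C(C)C)c([C@H]2C(C(=C)OC)=C([C@@H](C(=O)CCc3ccccc3)[C@@H](OB([C@H]3C[C@H]4C[C@@H]([C@@H]3C)C4(C)C)[C@H]3C[C@H]4C[C@@H]([C@@H]3C)C4(C)C)C=C)O[C@H]2C(C)(C)O[Si](CC)(CC)CC)c1 | intermediate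
23 | methyl 3-[(2R,3S)-5-[(4S,5S)-5-hydroxy-3-oxo-1-phenylhept-6-en-4-yl]-4-(1-methoxyethenyl)-2-[2-(triethylsilyloxy)propan-2-yl]-2,3-dihydrofuran-3-yl]-4-[tri(propan-2-yl)silyloxy]benzoate | COC(=O)c1ccc(O[Si](C(C)C)(C(C)C)C(C)C)c([C@H]2C(C(=C)OC)=C([C@@H](C(=O)CCc3ccccc3)[C@@H](O)C=C)O[C@H]2C(C)(C)O[Si](CC)(CC)CC)c1 | intermediate
24 | methyl 3-[(2R,3S,6S,7S)-6-hydroxy-4-methoxy-7-(3-phenylpropanoyl)-2-[2-(triethylsilyloxy)propan-2-yl]-2,3,6,7-tetrahydro-1-benzofuran-3-yl]-4-[tri(propan-2-yl)silyloxy]benzoate | COC(=O)c1ccc(O[Si](C(C)C)(C(C)C)C(C)C)c([C@H]2C3=C(O[C@H]2C(C)(C)O[Si](CC)(CC)CC)[C@@H](C(=O)CCc2ccccc2)[C@@H](O)C=C3OC)c1 | intermediate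
25 | methyl 4-hydroxy-3-[(2R,3S,6S,7S)-6-hydroxy-2-(2-hydroxypropan-2-yl)-4-methoxy-7-(3-phenylpropanoyl)-2,3,6,7-tetrahydro-1-benzofuran-3-yl]benzoate | COC(=O)c1ccc(O)c([C@H]2C3=C(O[C@H]2C(C)(C)O)[C@@H](C(=O)CCc2ccccc2)[C@@H](O)C=C3OC)c1 | target

**Step count and risks**
Total steps: 11. Longest linear sequence: 9 (steps 1, 2, 5, 6, 7, 8, 9, 10, 11).

Most likely to fail:

1. Step 5. The hindered aliphatic aldehyde may react slowly, so enal self-annulation competes, and cis-selectivity and ee may be modest. Fallback, from 8 back to 9: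
   - Add methyl propiolate to 8 with ZnMe2 and a ProPhenol ligand (antipode chosen for 4R) to give methyl (4R)-4-hydroxy-5-methyl-5-(triethylsilyloxy)hex-2-ynoate F1.
   - Silylate commercial methyl 4-hydroxy-3-iodobenzoate to methyl 3-iodo-4-[tri(propan-2-yl)silyloxy]benzoate F2.
   - Reductive hydroarylation of F1 with F2 (Pd(OAc)2, HCO2H, Et3N, DMF) lactonises in the flask to methyl 3-[(2R)-5-oxo-2-[2-(triethylsilyloxy)propan-2-yl]-2,5-dihydrofuran-3-yl]-4-[tri(propan-2-yl)silyloxy]benzoate F3.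
   - Hydrogenation over Pd on carbon delivers hydrogen anti to the bulky C2 substituent and gives cis-lactone 9.

2. Step 8. The zinc ketone enolate may transmetalate poorly or attack phosphorus. Fallback, from 15 and 16 back to 19:
   - Convert 16 (LiN(iPr)2, Me3SiCl) into trimethyl[(4-phenylbut-1-en-2-yl)oxy]silane F4.
   - Hydroborate with 9-BBN-H to 9-[4-phenyl-2-(trimethylsilyloxy)butyl]-9-borabicyclo[3.3.1]nonane F5.
   - B-alkyl Suzuki–Miyaura coupling with 15 (PdCl2(dppf), Cs2CO3, DMF/THF/H2O) gives the 5-[4-phenyl-2-(trimethylsilyloxy)butyl] dihydrofuran F6.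
   - K2CO3/MeOH at 0 °C frees the secondary alcohol F7, and Dess–Martin periodinane (NaHCO3 buffer) gives 19.

3. Step 9. Enolisation may be unselective, or the boron Lewis acid may attack the methoxydiene. Fallback, from 19 back to 24, closing ring A by the C6–C7 bond so that steps 9 and 10 are both replaced:
   - Formylate the terminal carbon of the methoxydiene with (chloromethylene)dimethyliminium chloride and 2,6-lutidine to the vinylogous iminium chloride F8.
   - Hydrolyse with aqueous NaOAc to the 1-methoxy-3-oxopropenyl dienal F9.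
   - Enolise the now doubly activated methylene with Ipc2BOTf (enantiomer giving 6S,7S) and iPr2NEt to the boron enolate F10, which closes onto the tethered aldehyde through a boron chelate (cis at C6/C7) to the cyclised borinate F11.
   - Buffered H2O2 work-up gives 24.

**Further compounds**
F1 | step 5 | methyl (4R)-4-hydroxy-5-methyl-5-(triethylsilyloxy)hex-2-ynoate | O[C@H](C#CC(=O)OC)C(C)(C)O[Si](CC)(CC)CC
F2 | step 5 | methyl 3-iodo-4-[tri(propan-2-yl)silyloxy]benzoate | COC(=O)c1ccc(O[Si](C(C)C)(C(C)C)C(C)C)c(I)c1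
F3 | step 5 | methyl 3-[(2R)-5-oxo-2-[2-(triethylsilyloxy)propan-2-yl]-2,5-dihydrofuran-3-yl]-4-[tri(propan-2-yl)silyloxy]benzoate | COC(=O)c1ccc(O[Si](C(C)C)(C(C)C)C(C)C)c(C2=CC(=O)O[C@H]2C(C)(C)O[Si](CC)(CC)CC)c1
F4 | step 8 | trimethyl[(4-phenylbut-1-en-2-yl)oxy]silane | C=C(CCc1ccccc1)O[Si](C)(C)C
F5 | step 8 | 9-[4-phenyl-2-(trimethylsilyloxy)butyl]-9-borabicyclo[3.3.1]nonane | C[Si](C)(C)OC(CCc1ccccc1)CB1C2CCCC1CCC2
F6 | step 8 | methyl 3-[(2R,3S)-4-(1-methoxyethenyl)-5-[4-phenyl-2-(trimethylsilyloxy)butyl]-2-[2-(triethylsilyloxy)propan-2-yl]-2,3-dihydrofuran-3-yl]-4-[tri(propan-2-yl)silyloxy]benzoate (both epimers at the silyloxy carbon) | COC(=O)c1ccc(O[Si](C(C)C)(C(C)C)C(C)C)c([C@H]2C(C(=C)OC)=C(CC(CCc3ccccc3)O[Si](C)(C)C)O[C@H]2C(C)(C)O[Si](CC)(CC)CC)c1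
F7 | step 8 | methyl 3-[(2R,3S)-5-(2-hydroxy-4-phenylbutyl)-4-(1-methoxyethenyl)-2-[2-(triethylsilyloxy)propan-2-yl]-2,3-dihydrofuran-3-yl]-4-[tri(propan-2-yl)silyloxy]benzoate (both carbinol epimers) | COC(=O)c1ccc(O[Si](C(C)C)(C(C)C)C(C)C)c([C@H]2C(C(=C)OC)=C(CC(O)CCc3ccccc3)O[C@H]2C(C)(C)O[Si](CC)(CC)CC)c1
F8 | step 9 | N-[3-methoxy-3-[(4S,5R)-4-aryl-2-(2-oxo-4-phenylbutyl)-5-[2-(triethylsilyloxy)propan-2-yl]-4,5-dihydrofuran-3-yl]prop-2-enylidene]-N-methylmethanaminium chloride (aryl = 5-methoxycarbonyl-2-[tri(propan-2-yl)silyloxy]phenyl) | COC(=O)c1ccc(O[Si](C(C)C)(C(C)C)C(C)C)c([C@H]2C(C(OC)=CC=[N+](C)C)=C(CC(=O)CCc3ccccc3)O[C@H]2C(C)(C)O[Si](CC)(CC)CC)c1.[Cl-]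
F9 | step 9 | methyl 3-[(2R,3S)-4-(1-methoxy-3-oxoprop-1-enyl)-5-(2-oxo-4-phenylbutyl)-2-[2-(triethylsilyloxy)propan-2-yl]-2,3-dihydrofuran-3-yl]-4-[tri(propan-2-yl)silyloxy]benzoate | COC(=O)c1ccc(O[Si](C(C)C)(C(C)C)C(C)C)c([C@H]2C(C(OC)=CC=O)=C(CC(=O)CCc3ccccc3)O[C@H]2C(C)(C)O[Si](CC)(CC)CC)c1
F10 | step 9 | (Z)-diisopinocampheylboron enolate of F9 (configuration of the Ipc groups not encoded in the SMILES of F10 or F11) | COC(=O)c1ccc(O[Si](C(C)C)(C(C)C)C(C)C)c([C@H]2C(C(OC)=CC=O)=C(/C=C(/CCc3ccccc3)OB(C3CC4CC(C3C)C4(C)C)C3CC4CC(C3C)C4(C)C)O[C@H]2C(C)(C)O[Si](CC)(CC)CC)c1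
F11 | step 9 | 6-O-diisopinocampheylborinate of 24 | COC(=O)c1ccc(O[Si](C(C)C)(C(C)C)C(C)C)c([C@H]2C3=C(O[C@H]2C(C)(C)O[Si](CC)(CC)CC)[C@@H](C(=O)CCc2ccccc2)[C@@H](OB(C2CC4CC(C2C)C4(C)C)C2CC4CC(C2C)C4(C)C)C=C3OC)c1
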